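A closed, stirred flask of Z and L makes G and Q, and G then slips into D, so the useful number is the fraction of the product left as G, not the G made.

| flask | Z | L | remark | time |
|---|---|---|---|---|
| noon | 0.28 M | 1.02 equiv | run made earlier |  |
| dusk | 0.93 M | 1.02 equiv | run made earlier |  |
| spring | 0.20 M | 0.82 equiv | run made earlier |  |
| Sunday's | 0.40 M | 0.260 equiv |  | 4.0 d |
| Wednesday's | 0.20 M | 1.02 equiv |  | 4.0 d |
| Tuesday's | 0.60 M | 0.340 equiv |  | 4.0 d |
| Saturday's | 0.40 M | 0.680 equiv |  | 4.0 d |
| Monday's | 0.60 M | 3.10 equiv |  | 4.0 d |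

| run | time / h | G / % | Z / % |
|---|---|---|---|
| noon | 4.00 | 33.5 | 66.5 |
| noon | 6.00 | 42.0 | 57.4 |
| noon | 10.0 | 52.6 | 46.3 |
| noon | 20.0 | 62.0 | 33.6 |
| noon | 30.0 | 64.8 | 28.2 |
| noon | 50.0 | 64.3 | 23.9 |
| dusk | 8.00 | 73.7 | 24.0 |
| dusk | 15.0 | 79.0 | 16.1 |
| dusk | 25.0 | 79.3 | 13.1 |
| dusk | 30.0 | 78.5 | 11.5 |
| dusk | 40.0 | 77.0 | 10.3 |
| dusk | 50.0 | 74.9 | 9.3 |
| spring | 4.00 | 22.3 | 77.6 |
| spring | 8.00 | 33.1 | 65.1 |
| spring | 15.0 | 43.7 | 54.2 |
| spring | 25.0 | 49.2 | 46.8 |
| spring | 50.0 | 49.8 | 40.5 |

(readings scatter by 0.3 percentage points)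

- the numbers in the tables scatter by 0.3 percentage points (one standard deviation)
- what may be going on: Z + L -> G + Q; L <-> E; G <-> D

- ranking by amount of G, in percent of the Z charged, from high to low, at 4.0 d (Sunday's / Wednesday's / Tuesday's / Saturday's / Monday's)
- the same order at 5.0 h (Sunday's / Wednesday's / Tuesday's / Saturday's / Monday's)
- the amount of G, in percent of the Z charged of the flask you put first, at 4.0 d
- the amount of G, in percent of the Z charged of the flask you put last, at 4.0 d

The gap between the Z consumed and the G found is taken as D. G over Z consumed reads 84.5% at the last noon reading, 82.6% in the dusk run and 83.7% in the spring run, although dusk charged 3.32 times the Z of noon. The loss of G therefore looks first order, and G in a flask is reckoned as its Z consumed times this share.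

The first noon reading, with nearly equal charges, gives Monday's Z a starting lifetime of 1.20 h at the L charged, its 3.10 equiv; that lifetime lengthens as L is used, but it starts far shorter than 4.0 d. Monday's G is thus the share itself. Plain decay from the dusk share means a rate of 0.00383 h⁻¹ and leaves 69.2% at 4.0 d.

That link is weak, since it lets no D return. In the dusk run, D grows by 0.00371 h⁻¹ early and by 0.00290 h⁻¹ late, slower although G averages 76.4% over the early stretch and 76.7% over the late one. Charging that slowing to the growing D gives a return rate of 0.00876 h⁻¹ and a forward rate of 0.00528 h⁻¹. The share then falls towards 62.4%, a loose value under the scatter of 0.3 percentage points. The standing share at 4.0 d, the fraction of the product left as G, comes to 72.2%, and this is the number for Monday's. In Sunday's, L is the limiting reagent, and its 0.260 equiv times the share gives an estimate of 18.8% of G.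

The forecast gives Monday's > Wednesday's > Saturday's > Tuesday's > Sunday's at 4.0 d and Monday's > Saturday's > Wednesday's > Tuesday's > Sunday's at 5.0 h, with 68% first and 17% last, noting “Saturday's and Wednesday's are nearly tied at 5 h”, and its top stands below the 72.2% reckoned here.

The flasks give Monday's > Wednesday's > Saturday's > Tuesday's > Sunday's at 4.0 d and Monday's > Saturday's > Wednesday's > Tuesday's > Sunday's at 5.0 h, with 74.7% in Monday's and 17.9% in Sunday's.

    Z + L → G + Q (k = 0.00785 M⁻¹ min⁻¹)
    L ⇌ E (K = 5.60, k = 3.77 × 10⁻⁴ min⁻¹)
    G ⇌ D (K = 0.447, k = 9.31 × 10⁻⁵ min⁻¹)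

Monday's holds Z 0% and D 25.3% at 4.00 d, so its G is its share, against the 72.2% reckoned. Sunday's has converted 23.7% of its Z by 4.00 d; times the share, that is 17.1% of G, and the flask holds 17.9%.

The data are calculated for substances that don't exist; noise was put on by code.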